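**Retrosynthetic overview**

1. The target is read as the (2S)-chromanol with a (24'S) tertiary allylic alcohol (side-chain atoms C1' to C33' counted from the chroman). The key disconnection is the C21'–C22' bond, formed as a C(sp3)–C(sp) bond with C22'–C23' at the alkyne oxidation level; a hydroxyl-directed trans-hydroalumination then returns the E alkene.
2. Enabling feature: the acyclic array O–C24'(CH3)–C23'H=C22'H–C21'H2–C20'(CH3)=C19'H. The oxygen on the fully substituted C24' sits where the oxygen of a farnesol 2,3-epoxide sits, so a 1-chloro-2,3-epoxide can be unzipped by base (release of oxirane strain) to the C22' acetylide with the S carbinol already in place; C21' is the E-terminal CH2 of a prenyl unit, i.e. a primary allylic bromide.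
3. Nucleophile half: E,E-farnesol, asymmetric epoxidation, epoxy chloride. Electrophile half: terminal allylic oxidation and bromination of a TIPS-protected (2S)-chroman carrying a pentaprenyl chain.
4. That chroman pentaene comes from a B-alkyl Suzuki coupling of a (2R)-2-vinylchroman with a C25 (E)-alkenyl iodide made from geranylgeraniol (propargylation, zirconium-catalysed carboalumination, iodination).
5. Rings: the arene (ring A) is bought. The dihydropyran ring (ring B) is the only ring made: first as a racemic ketal from 2,3-dimethylhydroquinone and methyl vinyl ketone, opened by olefination, then re-closed enantioselectively by palladium-catalysed asymmetric allylic O-alkylation, which sets C2. A final fluoride step frees the phenol.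

Key step: step 16

Remark: in step 6 the (R,R) ligand is taken to give the 2R vinylchroman from the E carbonate; if the first run shows the opposite sense, the (S,S) ligand is used with no other change.

**Route**

Step 1
Reactants: 1 2,3-dimethylbenzene-1,4-diol (2,3-dimethylhydroquinone); 2 but-3-en-2-one (methyl vinyl ketone)
Product: 3 rac-2-methoxy-2,7,8-trimethylchroman-6-ol
Conditions: HC(OMe)3, H2SO4 (cat.), MeOH, 0 °C to rt (1 in 1.5-fold excess, 2 added slowly)
Reagents that add atoms: trimethyl orthoformate, COC(OC)OC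
Why: Acid-catalysed Friedel–Crafts-type conjugate addition of the electron-rich hydroquinone to the enone, ortho to one hydroxyl, followed by ketalisation traps the adduct as the cyclic methyl ketal; the two free ring positions of 1 are equivalent, so the 7,8-dimethyl pattern follows without a regiochemical choice, and the racemic ketal carbon is erased in step 3.

Step 2
Reactants: 3 rac-2-methoxy-2,7,8-trimethylchroman-6-ol
Product: 5 rac-2,7,8-trimethyl-6-(triisopropylsilyloxy)chroman-2-ol, via TIPS-protected methyl ketal 4 (not isolated)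
Conditions: i-Pr3SiCl, imidazole, DMF, rt; then 1 M HCl, THF, rt
Reagents that add atoms: triisopropylsilyl chloride, CC(C)[Si](Cl)(C(C)C)C(C)C; water, O
Why: Silyl ether formation at the only free phenol (the closed ketal cannot open under these conditions) followed by mild acid hydrolysis of the mixed ketal gives the hemiketal that supplies the methyl ketone for olefination, the aryl TIPS ether being stable to dilute acid and to all later bases.

Step 3
Reactants: 5 rac-2,7,8-trimethyl-6-(triisopropylsilyloxy)chroman-2-ol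
Product: 6 ethyl (2E)-5-[2-hydroxy-3,4-dimethyl-5-(triisopropylsilyloxy)phenyl]-3-methylpent-2-enoate
Conditions: (EtO)2P(O)CH2CO2Et, NaH (2.2 equiv), THF, 0 °C to rt; E isomer separated by chromatography
Reagents that add atoms: triethyl phosphonoacetate, CCOC(=O)CP(=O)(OCC)OCC
Why: Horner–Wadsworth–Emmons olefination of the open hydroxy ketone tautomer (as its phenoxide) gives the trisubstituted enoate, the E isomer being expected as the major, thermodynamically preferred product and being separated from the Z isomer.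

Step 4
Reactants: 6 ethyl (2E)-5-[2-hydroxy-3,4-dimethyl-5-(triisopropylsilyloxy)phenyl]-3-methylpent-2-enoate
Product: 7 (2E)-5-[2-hydroxy-3,4-dimethyl-5-(triisopropylsilyloxy)phenyl]-3-methylpent-2-en-1-ol
Conditions: i-Bu2AlH (3.3 equiv), CH2Cl2, −78 to 0 °C
Reagents that add atoms: none
Why: 1,2-Reduction of the conjugated ester with i-Bu2AlH gives the allylic alcohol without touching the alkene or the silyl ether, the excess covering the free phenol.

Step 5
Reactants: 7 (2E)-5-[2-hydroxy-3,4-dimethyl-5-(triisopropylsilyloxy)phenyl]-3-methylpent-2-en-1-ol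
Product: 8 (2E)-5-[2-hydroxy-3,4-dimethyl-5-(triisopropylsilyloxy)phenyl]-3-methylpent-2-en-1-yl methyl carbonate
Conditions: ClCO2Me (1.1 equiv), pyridine, CH2Cl2, −20 °C
Reagents that add atoms: methyl chloroformate, COC(=O)Cl
Why: Chemoselective acylation, since the unhindered primary allylic alcohol should react with the chloroformate much faster at low temperature than the phenol, which is flanked by a methyl group and the side chain.

Step 6
Reactants: 8 (2E)-5-[2-hydroxy-3,4-dimethyl-5-(triisopropylsilyloxy)phenyl]-3-methylpent-2-en-1-yl methyl carbonate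
Product: 9 (2R)-2-ethenyl-2,7,8-trimethyl-6-(triisopropylsilyloxy)chroman
Conditions: Pd2(dba)3·CHCl3 (2 mol%), (R,R)-DACH-phenyl Trost ligand (6 mol%), AcOH (1 equiv), CH2Cl2, rt
Reagents that add atoms: none
Why: Trost asymmetric allylic alkylation in its intramolecular O-alkylation form: ionisation of the carbonate gives a pi-allyl complex of palladium, the phenol attacks the more substituted allyl terminus in a 6-exo closure of ring B, and the chiral diphosphine ligand selects the enantiotopic face so that the quaternary C2 centre is set as 2R (the vinyl precursor of the 2S centre of the target).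

Step 7
Reactants: 10 (2E,6E,10E)-3,7,11,15-tetramethylhexadeca-2,6,10,14-tetraen-1-ol (all-E geranylgeraniol)
Product: 11 (2E,6E,10E)-1-bromo-3,7,11,15-tetramethylhexadeca-2,6,10,14-tetraene
Conditions: PBr3 (0.4 equiv), Et2O, 0 °C
Reagents that add atoms: phosphorus tribromide, BrP(Br)Br
Why: Bromination of a primary allylic alcohol with PBr3 at low temperature proceeds by SN2 displacement of the phosphite ester without allylic transposition or loss of the E geometry.

Step 8
Reactants: 11 (2E,6E,10E)-1-bromo-3,7,11,15-tetramethylhexadeca-2,6,10,14-tetraene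
Product: 12 trimethyl[(5E,9E,13E)-6,10,14,18-tetramethylnonadeca-5,9,13,17-tetraen-1-yn-1-yl]silane
Conditions: 1-(trimethylsilyl)propyne, n-BuLi, THF, −78 °C; then 11, −78 °C to rt
Reagents that add atoms: 1-(trimethylsilyl)propyne, CC#C[Si](C)(C)C
Why: SN2 alkylation (propargylation) of the primary allylic bromide by lithiated 1-(trimethylsilyl)propyne, in which the silyl group blocks the alkyne terminus and steers the ambident anion to propargylic rather than allenic attack on the unhindered CH2Br.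

Step 9
Reactants: 12 trimethyl[(5E,9E,13E)-6,10,14,18-tetramethylnonadeca-5,9,13,17-tetraen-1-yn-1-yl]silane
Product: 13 (5E,9E,13E)-6,10,14,18-tetramethylnonadeca-5,9,13,17-tetraen-1-yne
Conditions: K2CO3 (cat.), MeOH/THF, rt
Reagents that add atoms: none
Why: Base-catalysed protodesilylation of the alkynylsilane in methanol frees the terminal alkyne and leaves the four alkenes unchanged.

Step 10
Reactants: 13 (5E,9E,13E)-6,10,14,18-tetramethylnonadeca-5,9,13,17-tetraen-1-yne
Product: 15 (1E,5E,9E,13E)-1-iodo-2,6,10,14,18-pentamethylnonadeca-1,5,9,13,17-pentaene, via alkenyldimethylalane 14 (not isolated)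
Conditions: AlMe3 (2.5 equiv), Cp2ZrCl2 (0.25 equiv), CH2Cl2, 0 °C to rt; then I2, THF, −30 to 0 °C
Reagents that add atoms: trimethylaluminium, C[Al](C)C; iodine, II
Why: Negishi zirconium-catalysed carboalumination adds methyl and aluminium syn across the terminal alkyne with aluminium on the terminal carbon, and iodinolysis with retention gives the (E)-2-methylalkenyl iodide; the remote trisubstituted alkenes should not react.

Step 11
Reactants: 9 (2R)-2-ethenyl-2,7,8-trimethyl-6-(triisopropylsilyloxy)chroman; 15 (1E,5E,9E,13E)-1-iodo-2,6,10,14,18-pentamethylnonadeca-1,5,9,13,17-pentaene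
Product: 17 (2S)-2,7,8-trimethyl-2-[(3E,7E,11E,15E)-4,8,12,16,20-pentamethylhenicosa-3,7,11,15,19-pentaen-1-yl]-6-(triisopropylsilyloxy)chroman, via B-alkyl-9-BBN borane 16 (not isolated)
Conditions: 9-BBN-H dimer (0.55 equiv), THF, rt; then 15, Pd(dppf)Cl2 (5 mol%), AsPh3 (10 mol%), aq. K3PO4 (3 M), DMF, rt
Reagents that add atoms: none
Why: B-alkyl Suzuki–Miyaura coupling: anti-Markovnikov hydroboration of the vinyl group by 9-BBN followed by zerovalent-palladium-catalysed sp3–sp2 coupling with retention of the alkenyl iodide geometry builds the C2'–C3' bond, the C2 centre not being involved (its descriptor becomes S only through the priority rules).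

Step 12
Reactants: 17 (2S)-2,7,8-trimethyl-2-[(3E,7E,11E,15E)-4,8,12,16,20-pentamethylhenicosa-3,7,11,15,19-pentaen-1-yl]-6-(triisopropylsilyloxy)chroman
Product: 18 (2E,6E,10E,14E,18E)-2,6,10,14,18-pentamethyl-21-[(2S)-2,7,8-trimethyl-6-(triisopropylsilyloxy)chroman-2-yl]henicosa-2,6,10,14,18-pentaen-1-ol
Conditions: SeO2 (0.3 equiv), t-BuOOH (2.5 equiv), salicylic acid (0.1 equiv), CH2Cl2, 0 °C to rt, stopped at partial conversion, 17 recycled
Reagents that add atoms: tert-butyl hydroperoxide, CC(C)(C)OO (oxygen, relayed by catalytic SeO2)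
Why: Selenium dioxide allylic oxidation (ene reaction then [2,3]-sigmatropic shift, run catalytically with t-BuOOH) should attack the E-methyl group of the terminal, least hindered trisubstituted alkene and give the (E)-allylic alcohol.

Step 13
Reactants: 18 (2E,6E,10E,14E,18E)-2,6,10,14,18-pentamethyl-21-[(2S)-2,7,8-trimethyl-6-(triisopropylsilyloxy)chroman-2-yl]henicosa-2,6,10,14,18-pentaen-1-ol
Product: 19 (2S)-2-[(3E,7E,11E,15E,19E)-21-bromo-4,8,12,16,20-pentamethylhenicosa-3,7,11,15,19-pentaen-1-yl]-2,7,8-trimethyl-6-(triisopropylsilyloxy)chroman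
Conditions: CBr4, PPh3, CH2Cl2, −20 to 0 °C; used without storage
Reagents that add atoms: carbon tetrabromide, BrC(Br)(Br)Br
Why: Appel bromination converts the primary allylic alcohol into the bromide by SN2 attack on the alkoxyphosphonium ion under neutral conditions, with no allylic transposition and no harm to the silyl ether.

Step 14
Reactants: 20 (2E,6E)-3,7,11-trimethyldodeca-2,6,10-trien-1-ol (E,E-farnesol)
Product: 21 [(2S,3S)-3-[(3E)-4,8-dimethylnona-3,7-dien-1-yl]-3-methyloxiran-2-yl]methanol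
Conditions: Ti(OiPr)4 (5 mol%), L-(+)-diethyl tartrate (6 mol%), t-BuOOH (2 equiv), 4 Å molecular sieves, CH2Cl2, −20 °C
Reagents that add atoms: tert-butyl hydroperoxide, CC(C)(C)OO
Why: Sharpless asymmetric epoxidation of the allylic alcohol is chemoselective for the 2,3-alkene, and L-(+)-diethyl tartrate delivers oxygen to the face that gives the (2S,3S)-epoxide, which fixes the future carbinol centre as S.

Step 15
Reactants: 21 [(2S,3S)-3-[(3E)-4,8-dimethylnona-3,7-dien-1-yl]-3-methyloxiran-2-yl]methanol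
Product: 22 (2S,3R)-3-(chloromethyl)-2-[(3E)-4,8-dimethylnona-3,7-dien-1-yl]-2-methyloxirane
Conditions: PPh3, CCl4, NaHCO3, reflux
Reagents that add atoms: carbon tetrachloride, ClC(Cl)(Cl)Cl
Why: Appel chlorination of the primary alcohol gives the epoxy chloride under buffered conditions that leave the oxirane and both alkenes intact; no bond to a stereocentre is broken and the descriptor of the CH carbon changes only through the priority rules.

Step 16
Reactants: 22 (2S,3R)-3-(chloromethyl)-2-[(3E)-4,8-dimethylnona-3,7-dien-1-yl]-2-methyloxirane; 19 (2S)-2-[(3E,7E,11E,15E,19E)-21-bromo-4,8,12,16,20-pentamethylhenicosa-3,7,11,15,19-pentaen-1-yl]-2,7,8-trimethyl-6-(triisopropylsilyloxy)chroman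
Product: 24 (2S)-2-[(3E,7E,11E,15E,19E,24S,27E)-24-hydroxy-4,8,12,16,20,24,28,32-octamethyltritriaconta-3,7,11,15,19,27,31-heptaen-22-yn-1-yl]-2,7,8-trimethyl-6-(triisopropylsilyloxy)chroman, via dilithium alkynide alkoxide 23 (not isolated)
Conditions: 22 (1.3 equiv), LiN(i-Pr)2 (3.0 equiv per 22), THF, −40 to 0 °C; then CuBr·SMe2 (0.3 equiv), 19 (1.0 equiv), THF/DMPU, −30 °C to rt; H2O quench
Reagents that add atoms: none
Why: LiN(i-Pr)2 removes a proton from the CH2Cl carbon of 22 with antiperiplanar opening of the strained oxirane (C–O cleavage at the CH carbon), a second equivalent eliminates HCl from the resulting chlorovinyl alkoxide and a third deprotonates the terminal alkyne, so that 23 carries the lithium acetylide at the bond-forming carbon and the (S)-tertiary alkoxide next to it. Transmetalation to monovalent copper and SN2-type attack on the primary allylic bromide 19 then forms the C(sp)–C(sp3) bond of the 1,4-enyne. The closest known reaction types are the base-induced fragmentation of 2,3-epoxy chlorides to propargylic alcohols with in-flask alkylation of the acetylide, and the copper-catalysed acetylide–allyl halide coupling used for skipped enynes. No ring is closed and no stereocentre is created: the C–O bond at the carbinol carbon is never broken, so the S configuration from step 14 is carried through, and the chroman centre is remote. The step needs alpha over gamma attack on the allyl unit, retention of its E geometry and C- over O-alkylation; the gamma carbon is secondary and flanked by the 2-methyl group, the copper acetylide is a soft carbon nucleophile that does not pass through a free allyl cation, and the lithium tertiary alkoxide is too hindered to compete. The alkyne oxidation level that makes this possible is removed in step 17.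

Step 17
Reactants: 24 (2S)-2-[(3E,7E,11E,15E,19E,24S,27E)-24-hydroxy-4,8,12,16,20,24,28,32-octamethyltritriaconta-3,7,11,15,19,27,31-heptaen-22-yn-1-yl]-2,7,8-trimethyl-6-(triisopropylsilyloxy)chroman
Product: 25 (2S)-2-[(3E,7E,11E,15E,19E,22E,24S,27E)-24-hydroxy-4,8,12,16,20,24,28,32-octamethyltritriaconta-3,7,11,15,19,22,27,31-octaen-1-yl]-2,7,8-trimethyl-6-(triisopropylsilyloxy)chroman
Conditions: NaAlH2(OCH2CH2OMe)2 (3 equiv), THF, 0 °C to rt; aq. potassium sodium tartrate
Reagents that add atoms: none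
Why: Hydroxyl-directed trans-hydroalumination of the propargylic alcohol: the alkoxyaluminate delivers hydride intramolecularly to the proximal alkyne carbon, and protonolysis of the five-membered alkenylaluminate gives only the E alkene, while isolated alkenes and the aryl silyl ether should not react.

Step 18
Reactants: 25 (2S)-2-[(3E,7E,11E,15E,19E,22E,24S,27E)-24-hydroxy-4,8,12,16,20,24,28,32-octamethyltritriaconta-3,7,11,15,19,22,27,31-octaen-1-yl]-2,7,8-trimethyl-6-(triisopropylsilyloxy)chroman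
Product: 26 (2S)-2-[(3E,7E,11E,15E,19E,22E,24S,27E)-24-hydroxy-4,8,12,16,20,24,28,32-octamethyltritriaconta-3,7,11,15,19,22,27,31-octaen-1-yl]-2,7,8-trimethylchroman-6-ol
Conditions: Bu4NF/AcOH (1:1), THF, 0 °C, under argon
Reagents that add atoms: none
Why: Fluoride-induced cleavage of the aryl silyl ether under acetic acid buffering frees the phenol without exposing the tertiary allylic alcohol and the skipped diene to acid or the chromanol to basic oxidation.

**Compound list**

1 | 2,3-dimethylbenzene-1,4-diol | Cc1c(O)ccc(O)c1C | starting material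
2 | but-3-en-2-one | CC(=O)C=C | starting material
3 | rac-2-methoxy-2,7,8-trimethylchroman-6-ol | COC1(C)CCc2cc(O)c(C)c(C)c2O1 | intermediate
4 | rac-triisopropyl[(2-methoxy-2,7,8-trimethylchroman-6-yl)oxy]silane | COC1(C)CCc2cc(O[Si](C(C)C)(C(C)C)C(C)C)c(C)c(C)c2O1 | intermediate (not isolated)
5 | rac-2,7,8-trimethyl-6-(triisopropylsilyloxy)chroman-2-ol | CC1(O)CCc2cc(O[Si](C(C)C)(C(C)C)C(C)C)c(C)c(C)c2O1 | intermediate
6 | ethyl (2E)-5-[2-hydroxy-3,4-dimethyl-5-(triisopropylsilyloxy)phenyl]-3-methylpent-2-enoate | CCOC(=O)/C=C(\C)CCc1cc(O[Si](C(C)C)(C(C)C)C(C)C)c(C)c(C)c1O | intermediate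
7 | (2E)-5-[2-hydroxy-3,4-dimethyl-5-(triisopropylsilyloxy)phenyl]-3-methylpent-2-en-1-ol | OC/C=C(\C)CCc1cc(O[Si](C(C)C)(C(C)C)C(C)C)c(C)c(C)c1O | intermediate
8 | (2E)-5-[2-hydroxy-3,4-dimethyl-5-(triisopropylsilyloxy)phenyl]-3-methylpent-2-en-1-yl methyl carbonate | COC(=O)OC/C=C(\C)CCc1cc(O[Si](C(C)C)(C(C)C)C(C)C)c(C)c(C)c1O | intermediate
9 | (2R)-2-ethenyl-2,7,8-trimethyl-6-(triisopropylsilyloxy)chroman | C=C[C@@]1(C)CCc2cc(O[Si](C(C)C)(C(C)C)C(C)C)c(C)c(C)c2O1 | intermediate
10 | (2E,6E,10E)-3,7,11,15-tetramethylhexadeca-2,6,10,14-tetraen-1-ol | CC(C)=CCC/C(C)=C/CC/C(C)=C/CC/C(C)=C/CO | starting material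
11 | (2E,6E,10E)-1-bromo-3,7,11,15-tetramethylhexadeca-2,6,10,14-tetraene | CC(C)=CCC/C(C)=C/CC/C(C)=C/CC/C(C)=C/CBr | intermediate
12 | trimethyl[(5E,9E,13E)-6,10,14,18-tetramethylnonadeca-5,9,13,17-tetraen-1-yn-1-yl]silane | CC(C)=CCC/C(C)=C/CC/C(C)=C/CC/C(C)=C/CCC#C[Si](C)(C)C | intermediate
13 | (5E,9E,13E)-6,10,14,18-tetramethylnonadeca-5,9,13,17-tetraen-1-yne | CC(C)=CCC/C(C)=C/CC/C(C)=C/CC/C(C)=C/CCC#C | intermediate
14 | dimethyl[(1E,5E,9E,13E)-2,6,10,14,18-pentamethylnonadeca-1,5,9,13,17-pentaen-1-yl]alane | CC(C)=CCC/C(C)=C/CC/C(C)=C/CC/C(C)=C/CC/C(C)=C/[Al](C)C | intermediate (not isolated)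
15 | (1E,5E,9E,13E)-1-iodo-2,6,10,14,18-pentamethylnonadeca-1,5,9,13,17-pentaene | CC(C)=CCC/C(C)=C/CC/C(C)=C/CC/C(C)=C/CC/C(C)=C/I | intermediate
16 | 9-{2-[(2S)-2,7,8-trimethyl-6-(triisopropylsilyloxy)chroman-2-yl]ethyl}-9-borabicyclo[3.3.1]nonane | B1(CC[C@@]2(C)CCc3cc(O[Si](C(C)C)(C(C)C)C(C)C)c(C)c(C)c3O2)C2CCCC1CCC2 | intermediate (not isolated)
17 | (2S)-2,7,8-trimethyl-2-[(3E,7E,11E,15E)-4,8,12,16,20-pentamethylhenicosa-3,7,11,15,19-pentaen-1-yl]-6-(triisopropylsilyloxy)chroman | CC(C)=CCC/C(C)=C/CC/C(C)=C/CC/C(C)=C/CC/C(C)=C/CC[C@@]1(C)CCc2cc(O[Si](C(C)C)(C(C)C)C(C)C)c(C)c(C)c2O1 | intermediate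
18 | (2E,6E,10E,14E,18E)-2,6,10,14,18-pentamethyl-21-[(2S)-2,7,8-trimethyl-6-(triisopropylsilyloxy)chroman-2-yl]henicosa-2,6,10,14,18-pentaen-1-ol | OC/C(C)=C/CC/C(C)=C/CC/C(C)=C/CC/C(C)=C/CC/C(C)=C/CC[C@@]1(C)CCc2cc(O[Si](C(C)C)(C(C)C)C(C)C)c(C)c(C)c2O1 | intermediate
19 | (2S)-2-[(3E,7E,11E,15E,19E)-21-bromo-4,8,12,16,20-pentamethylhenicosa-3,7,11,15,19-pentaen-1-yl]-2,7,8-trimethyl-6-(triisopropylsilyloxy)chroman | BrC/C(C)=C/CC/C(C)=C/CC/C(C)=C/CC/C(C)=C/CC/C(C)=C/CC[C@@]1(C)CCc2cc(O[Si](C(C)C)(C(C)C)C(C)C)c(C)c(C)c2O1 | intermediate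
20 | (2E,6E)-3,7,11-trimethyldodeca-2,6,10-trien-1-ol | CC(C)=CCC/C(C)=C/CC/C(C)=C/CO | starting material
21 | [(2S,3S)-3-[(3E)-4,8-dimethylnona-3,7-dien-1-yl]-3-methyloxiran-2-yl]methanol | CC(C)=CCC/C(C)=C/CC[C@]1(C)O[C@H]1CO | intermediate
22 | (2S,3R)-3-(chloromethyl)-2-[(3E)-4,8-dimethylnona-3,7-dien-1-yl]-2-methyloxirane | CC(C)=CCC/C(C)=C/CC[C@]1(C)O[C@H]1CCl | intermediate
23 | dilithium (3S,6E)-3,7,11-trimethyl-3-oxidododeca-6,10-dien-1-yn-1-ide | [Li+].[Li+].CC(C)=CCC/C(C)=C/CC[C@](C)([O-])C#[C-] | intermediate (not isolated)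
24 | (2S)-2-[(3E,7E,11E,15E,19E,24S,27E)-24-hydroxy-4,8,12,16,20,24,28,32-octamethyltritriaconta-3,7,11,15,19,27,31-heptaen-22-yn-1-yl]-2,7,8-trimethyl-6-(triisopropylsilyloxy)chroman | CC(C)=CCC/C(C)=C/CC[C@](C)(O)C#CC/C(C)=C/CC/C(C)=C/CC/C(C)=C/CC/C(C)=C/CC/C(C)=C/CC[C@@]1(C)CCc2cc(O[Si](C(C)C)(C(C)C)C(C)C)c(C)c(C)c2O1 | intermediate
25 | (2S)-2-[(3E,7E,11E,15E,19E,22E,24S,27E)-24-hydroxy-4,8,12,16,20,24,28,32-octamethyltritriaconta-3,7,11,15,19,22,27,31-octaen-1-yl]-2,7,8-trimethyl-6-(triisopropylsilyloxy)chroman | CC(C)=CCC/C(C)=C/CC[C@](C)(O)/C=C/C/C(C)=C/CC/C(C)=C/CC/C(C)=C/CC/C(C)=C/CC/C(C)=C/CC[C@@]1(C)CCc2cc(O[Si](C(C)C)(C(C)C)C(C)C)c(C)c(C)c2O1 | intermediate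
26 | (2S)-2-[(3E,7E,11E,15E,19E,22E,24S,27E)-24-hydroxy-4,8,12,16,20,24,28,32-octamethyltritriaconta-3,7,11,15,19,22,27,31-octaen-1-yl]-2,7,8-trimethylchroman-6-ol | CC(C)=CCC/C(C)=C/CC[C@](C)(O)/C=C/C/C(C)=C/CC/C(C)=C/CC/C(C)=C/CC/C(C)=C/CC/C(C)=C/CC[C@@]1(C)CCc2cc(O)c(C)c(C)c2O1 | target

**Step count and risks**

Total step count: 18. Longest linear sequence: 12 steps (steps 1–6, 11–13 and 16–18).

Steps most likely to fail:

Step 12. The oxidation may not discriminate well enough between the terminal alkene and the four internal ones (attack at internal allylic CH2 groups), and over-oxidation to the enal may occur. Fallback: the terminal oxygen is introduced before the arene is present and by a different principle. The fallback sets out from 15. NBS in aqueous THF at 0 °C, which in polyprenyl chains reacts at the terminal alkene, gives the bromohydrin (6E,10E,14E,18E)-3-bromo-19-iodo-2,6,10,14,18-pentamethylnonadeca-6,10,14,18-tetraen-2-ol F1. K2CO3 in MeOH closes it to the terminal epoxide 3-[(3E,7E,11E,15E)-16-iodo-3,7,11,15-tetramethylhexadeca-3,7,11,15-tetraen-1-yl]-2,2-dimethyloxirane F2. Et2Al(TMP) in toluene at 0 °C isomerises it to the isopropenyl carbinol (6E,10E,14E,18E)-19-iodo-2,6,10,14,18-pentamethylnonadeca-1,6,10,14,18-pentaen-3-ol F3. B-alkyl Suzuki coupling of F3 with borane 16 under the conditions of step 11 gives (2S)-2-[(3E,7E,11E,15E)-19-hydroxy-4,8,12,16,20-pentamethylhenicosa-3,7,11,15,20-pentaen-1-yl]-2,7,8-trimethyl-6-(triisopropylsilyloxy)chroman F4. SOCl2 in Et2O at 0 °C then converts F4 with allylic transposition (SNi') into the primary (E)-allylic chloride (2S)-2-[(3E,7E,11E,15E,19E)-21-chloro-4,8,12,16,20-pentamethylhenicosa-3,7,11,15,19-pentaen-1-yl]-2,7,8-trimethyl-6-(triisopropylsilyloxy)chroman F5. F5 takes the place of 19 in step 16, and the route is rejoined at 24.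

Step 16. The fragmentation may stop short of the acetylide, or the copper-mediated capture may be diverted (gamma attack, O-allylation, base-induced elimination of the bromide). Fallback: the bond is made at the alkene oxidation level by alkenyl–allyl coupling. The fallback sets out from 22 (with 19). Dianion 23 is quenched with water to give (3S,6E)-3,7,11-trimethyldodeca-6,10-dien-1-yn-3-ol F6, which is silylated (Et3SiOTf, 2,6-lutidine, CH2Cl2) to triethyl{[(3S,6E)-3,7,11-trimethyldodeca-6,10-dien-1-yn-3-yl]oxy}silane F7. Hydrozirconation with Cp2Zr(H)Cl in THF gives the (E)-alkenylzirconocene chloride chlorobis(cyclopentadienyl)[(1E,3S,6E)-3,7,11-trimethyl-3-(triethylsilyloxy)dodeca-1,6,10-trien-1-yl]zirconium F8. F8 is coupled in the same flask with 19 under Pd(PPh3)4 catalysis (Negishi-type coupling with retention on both partners) to the triethylsilyl ether of 25, (2S)-2-[(3E,7E,11E,15E,19E,22E,24S,27E)-4,8,12,16,20,24,28,32-octamethyl-24-(triethylsilyloxy)tritriaconta-3,7,11,15,19,22,27,31-octaen-1-yl]-2,7,8-trimethyl-6-(triisopropylsilyloxy)chroman F9. Bu4NF in THF removes both silyl groups and the route comes back at 26, steps 17 and 18 being replaced.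

Step 6. Facial selection in the ring closure may be low or of the opposite sense, and equilibration of the pi-allyl intermediates makes it sensitive to the E/Z purity of 8. Fallback: the C2 centre is set by a reagent-controlled epoxidation and a stereospecific ring closure. The fallback sets out from 7. Sharpless epoxidation with Ti(OiPr)4, L-(+)-diethyl tartrate and t-BuOOH gives [(2S,3S)-3-{2-[2-hydroxy-3,4-dimethyl-5-(triisopropylsilyloxy)phenyl]ethyl}-3-methyloxiran-2-yl]methanol F10. Catalytic camphorsulfonic acid in CH2Cl2 at 0 °C lets the phenol open the oxirane at its tertiary carbon in a 6-exo closure with inversion, giving (1S)-1-[(2R)-2,7,8-trimethyl-6-(triisopropylsilyloxy)chroman-2-yl]ethane-1,2-diol F11. NaIO4 in aqueous THF cleaves the diol to (2R)-2,7,8-trimethyl-6-(triisopropylsilyloxy)chroman-2-carbaldehyde F12. Wittig methylenation (Ph3PCH3Br, KOt-Bu, THF) then returns the route at 9, steps 5 and 6 being replaced.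

Further compounds
F1 | step 12 | (6E,10E,14E,18E)-3-bromo-19-iodo-2,6,10,14,18-pentamethylnonadeca-6,10,14,18-tetraen-2-ol | CC(C)(O)C(Br)CC/C(C)=C/CC/C(C)=C/CC/C(C)=C/CC/C(C)=C/I
F2 | step 12 | 3-[(3E,7E,11E,15E)-16-iodo-3,7,11,15-tetramethylhexadeca-3,7,11,15-tetraen-1-yl]-2,2-dimethyloxirane | CC1(C)OC1CC/C(C)=C/CC/C(C)=C/CC/C(C)=C/CC/C(C)=C/I
F3 | step 12 | (6E,10E,14E,18E)-19-iodo-2,6,10,14,18-pentamethylnonadeca-1,6,10,14,18-pentaen-3-ol | C=C(C)C(O)CC/C(C)=C/CC/C(C)=C/CC/C(C)=C/CC/C(C)=C/I
F4 | step 12 | (2S)-2-[(3E,7E,11E,15E)-19-hydroxy-4,8,12,16,20-pentamethylhenicosa-3,7,11,15,20-pentaen-1-yl]-2,7,8-trimethyl-6-(triisopropylsilyloxy)chroman | C=C(C)C(O)CC/C(C)=C/CC/C(C)=C/CC/C(C)=C/CC/C(C)=C/CC[C@@]1(C)CCc2cc(O[Si](C(C)C)(C(C)C)C(C)C)c(C)c(C)c2O1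
F5 | step 12 | (2S)-2-[(3E,7E,11E,15E,19E)-21-chloro-4,8,12,16,20-pentamethylhenicosa-3,7,11,15,19-pentaen-1-yl]-2,7,8-trimethyl-6-(triisopropylsilyloxy)chroman | ClC/C(C)=C/CC/C(C)=C/CC/C(C)=C/CC/C(C)=C/CC/C(C)=C/CC[C@@]1(C)CCc2cc(O[Si](C(C)C)(C(C)C)C(C)C)c(C)c(C)c2O1
F6 | step 16 | (3S,6E)-3,7,11-trimethyldodeca-6,10-dien-1-yn-3-ol | CC(C)=CCC/C(C)=C/CC[C@](C)(O)C#C
F7 | step 16 | triethyl{[(3S,6E)-3,7,11-trimethyldodeca-6,10-dien-1-yn-3-yl]oxy}silane | CC(C)=CCC/C(C)=C/CC[C@](C)(O[Si](CC)(CC)CC)C#C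
F8 | step 16 | chlorobis(cyclopentadienyl)[(1E,3S,6E)-3,7,11-trimethyl-3-(triethylsilyloxy)dodeca-1,6,10-trien-1-yl]zirconium | CC(C)=CCC/C(C)=C/CC[C@](C)(O[Si](CC)(CC)CC)/C=C/[Zr+2]Cl.c1cc[cH-]c1.c1cc[cH-]c1
F9 | step 16 | (2S)-2-[(3E,7E,11E,15E,19E,22E,24S,27E)-4,8,12,16,20,24,28,32-octamethyl-24-(triethylsilyloxy)tritriaconta-3,7,11,15,19,22,27,31-octaen-1-yl]-2,7,8-trimethyl-6-(triisopropylsilyloxy)chroman | CC(C)=CCC/C(C)=C/CC[C@](C)(O[Si](CC)(CC)CC)/C=C/C/C(C)=C/CC/C(C)=C/CC/C(C)=C/CC/C(C)=C/CC/C(C)=C/CC[C@@]1(C)CCc2cc(O[Si](C(C)C)(C(C)C)C(C)C)c(C)c(C)c2O1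
F10 | step 6 | [(2S,3S)-3-{2-[2-hydroxy-3,4-dimethyl-5-(triisopropylsilyloxy)phenyl]ethyl}-3-methyloxiran-2-yl]methanol | Oc1c(C)c(C)c(O[Si](C(C)C)(C(C)C)C(C)C)cc1CC[C@]1(C)O[C@H]1CO
F11 | step 6 | (1S)-1-[(2R)-2,7,8-trimethyl-6-(triisopropylsilyloxy)chroman-2-yl]ethane-1,2-diol | OC[C@H](O)[C@@]1(C)CCc2cc(O[Si](C(C)C)(C(C)C)C(C)C)c(C)c(C)c2O1
F12 | step 6 | (2R)-2,7,8-trimethyl-6-(triisopropylsilyloxy)chroman-2-carbaldehyde | O=C[C@@]1(C)CCc2cc(O[Si](C(C)C)(C(C)C)C(C)C)c(C)c(C)c2O1
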